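**Assumption:** the SMILES decodes to the (2S)-flavanone carrying an (E)-geranyl group at C6 (5,7,4'-trihydroxy-3',5'-dimethoxy pattern). The in-flask desilylation that ends step 4 is counted as part of that step.

## Retrosynthetic overview
1. Open ring C at O1–C2 (retro-oxa-Michael) to a 3'-geranyl-2',4',6'-trihydroxychalcone whose ring B phenol is silylated. This C–O closure is the last skeletal event; it sets C2 as (S) and decides 6-geranyl versus 8-geranyl.
2. Cut the chalcone at Cα=Cβ (aldol condensation) into 3-geranylphloroacetophenone and O-silyl syringaldehyde.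
3. 3-Geranylphloroacetophenone comes from C-geranylation of phloroacetophenone with geranyl bromide, and the silyl aldehyde comes from syringaldehyde.
4. Ring order: rings A and B are bought as arenes. Ring C (the pyranone) is the only ring made, in the last step.

**Catalyst for step 4 (bought, not numbered):** quinine- or quinidine-derived squaramide 3-{[3,5-bis(trifluoromethyl)phenyl]amino}-4-[(6'-methoxycinchonan-9-yl)amino]cyclobut-3-ene-1,2-dione, C32H28F6N4O3 (one pseudoenantiomer of the 9-epi series, written and drawn without stereodescriptors).
SMILES: O=C1C(Nc2cc(C(F)(F)F)cc(C(F)(F)F)c2)=C(NC(c2ccnc3ccc(OC)cc23)C2CC3CCN2CC3C=C)C1=O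

## Route

Step 1
Reactants: 1 2,4,6-trihydroxyacetophenone (phloroacetophenone); 2 geranyl bromide [(2E)-1-bromo-3,7-dimethylocta-2,6-diene]
Product: 3 3-geranyl-2,4,6-trihydroxyacetophenone
Conditions: K2CO3 (1.0 equiv), acetone, reflux, 6 h; 1 in 1.5-fold excess over 2
Reagents that add atoms: none
Why: Phenoxide C-alkylation (SN2 at the primary allylic bromide): the ambident phloroglucinol-type anion reacts at the carbon between two oxygens, C3 and C5 are equivalent so only one mono-C-geranyl product can form, the (E)-alkene is untouched, and the excess of 1 limits double alkylation.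

Step 2
Reactants: 4 syringaldehyde (4-hydroxy-3,5-dimethoxybenzaldehyde)
Product: 5 4-(tert-butyldimethylsilyloxy)-3,5-dimethoxybenzaldehyde
Conditions: TBSCl (1.2 equiv), imidazole (2.5 equiv), DMF, 23 °C, 12 h
Reagents that add atoms: tert-butyldimethylsilyl chloride (TBSCl), CC(C)(C)[Si](C)(C)Cl
Why: Standard imidazole-promoted phenol silylation, which masks the 4-OH that as a phenoxide would deactivate the aldehyde in step 3 and the enone in step 4.

Step 3
Reactants: 3 3-geranyl-2,4,6-trihydroxyacetophenone; 5 4-(tert-butyldimethylsilyloxy)-3,5-dimethoxybenzaldehyde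
Product: 7 (2E)-3-[4-(tert-butyldimethylsilyloxy)-3,5-dimethoxyphenyl]-1-(3-geranyl-2,4,6-trihydroxyphenyl)prop-2-en-1-one, via aldol adduct 6 (not isolated)
Conditions: LiN(SiMe3)2 (5 equiv), THF, −78 to 0 °C; then 5 (1.1 equiv), −78 to 23 °C, 18 h; inverse quench into cold 1 M HCl; silica gel doped with 0.5% AcOH
Reagents that add atoms: none
Why: Claisen–Schmidt aldol condensation through the tetralithiated ketone (three phenoxides plus enolate), a known protecting-group-free entry to 2',4',6'-trihydroxychalcones, in which the non-enolisable aldehyde 5 is the only electrophile, E1cB loss of hydroxide from 6 gives the (E)-enone, and the open chalcone polyanion rather than a flavanone is the resting state in strong base.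

Step 4
Reactants: 7 (2E)-3-[4-(tert-butyldimethylsilyloxy)-3,5-dimethoxyphenyl]-1-(3-geranyl-2,4,6-trihydroxyphenyl)prop-2-en-1-one
Product: 9 (2S)-6-geranyl-5,7-dihydroxy-2-(4-hydroxy-3,5-dimethoxyphenyl)chroman-4-one (target), via silyl-protected (2S)-flavanone 8 (not isolated)
Conditions: quinine- or quinidine-derived squaramide C32H28F6N4O3 (10 mol %; whichever pseudoenantiomer leads to the 2S series), toluene/CH2Cl2 1:1 (0.05 M), −30 °C, 48–72 h; then AcOH (3 equiv), Bu4NF (1.3 equiv, THF), 0 °C, 1 h
Reagents that add atoms: none
Why: Proposed new method: site- and enantioselective intramolecular oxa-Michael addition of an unactivated, unprotected, non-symmetric 2',6'-dihydroxychalcone under bifunctional squaramide/tertiary-amine catalysis; the squaramide N–H pair binds the ketone oxygen, which is already polarised by the geranyl-buttressed 2'-OH···O=C hydrogen bond (an internal Brønsted acid doing the job of the ester activator needed so far), and the quinuclidine nitrogen deprotonates the only non-chelated ortho phenol, the less hindered and more acidic 6'-OH next to C5'-H, while the geranyl CH2 blocks access to 2'-OH, so O6' adds to the Si face of C-β inside the chiral ion pair of the chosen pseudoenantiomer, forming O1–C2 with (S) configuration and leaving geranyl at C6; closure is practically irreversible at −30 °C because the flavanone keeps a chelated 5-OH, the silyl ether shuts off racemisation through a para-quinone methide, and acetic-acid-buffered fluoride first protonates the catalyst and then frees the 4'-OH without touching C2; the closest known reaction type is the cinchona (thio)urea-catalysed oxa-Michael cyclisation of ester-activated 2'-hydroxychalcones (alkylidene β-keto esters) and of phenol-tethered enones to chromans, whereas plain 2'-hydroxychalcones have so far given only moderate ee and no case has had to choose between two different phenols.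

## Compound list
1 | 2,4,6-trihydroxyacetophenone (phloroacetophenone) | CC(=O)c1c(O)cc(O)cc1O | starting material
2 | geranyl bromide, (2E)-1-bromo-3,7-dimethylocta-2,6-diene | BrC/C=C(\C)CCC=C(C)C | starting material
3 | 3-geranyl-2,4,6-trihydroxyacetophenone | CC(=O)c1c(O)cc(O)c(C/C=C(\C)CCC=C(C)C)c1O | intermediate
4 | syringaldehyde | COc1cc(C=O)cc(OC)c1O | starting material
5 | 4-(tert-butyldimethylsilyloxy)-3,5-dimethoxybenzaldehyde | COc1cc(C=O)cc(OC)c1O[Si](C)(C)C(C)(C)C | intermediate
6 | aldol adduct, racemic β-hydroxy ketone (present as its lithium salt, drawn neutral) | COc1cc(C(O)CC(=O)c2c(O)cc(O)c(C/C=C(\C)CCC=C(C)C)c2O)cc(OC)c1O[Si](C)(C)C(C)(C)C | intermediate (not isolated)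
7 | (E)-chalcone: 4-O-TBS-3,5-dimethoxy-3'-geranyl-2',4',6'-trihydroxychalcone | COc1cc(/C=C/C(=O)c2c(O)cc(O)c(C/C=C(\C)CCC=C(C)C)c2O)cc(OC)c1O[Si](C)(C)C(C)(C)C | intermediate
8 | (2S)-2-[4-(tert-butyldimethylsilyloxy)-3,5-dimethoxyphenyl]-6-geranyl-5,7-dihydroxychroman-4-one | COc1cc([C@@H]2CC(=O)c3c(cc(O)c(C/C=C(\C)CCC=C(C)C)c3O)O2)cc(OC)c1O[Si](C)(C)C(C)(C)C | intermediate (not isolated)
9 | (2S)-6-geranyl-5,7-dihydroxy-2-(4-hydroxy-3,5-dimethoxyphenyl)chroman-4-one | COc1cc([C@@H]2CC(=O)c3c(cc(O)c(C/C=C(\C)CCC=C(C)C)c3O)O2)cc(OC)c1O | target

## Step count and risks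
Total steps: 4, with step 4 run as a two-stage one-flask operation. Longest linear sequence: 3 (steps 1, 3, 4).

**Step 4 (the new step, highest risk).**
- Possible failures:
  - The ee is too low.
  - The 6-geranyl/8-geranyl ratio is too low.
  - Turnover is slow because the most acidic 4'-OH ties up the amine.
  - The facial sense is misassigned when the two pseudoenantiomers are compared.
- Checks:
  - Regiochemistry is read by HMBC, where the chelated 5-OH correlates to the geranyl-bearing C6.
  - The ee is measured by chiral HPLC.
  - Configuration is read by ECD, where the (2S) series shows a positive band near 330 nm and a negative band near 290 nm.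
- The route is written for the pseudoenantiomer that gives 9. The formula (C32H28F6N4O3) and the protocol are the same whichever that proves to be.
- Fallback (known chemistry, resolution in place of asymmetric catalysis), setting out from 7 and coming back at 9: 7 is desilylated with Bu4NF/AcOH in THF to the free tetrahydroxychalcone F1. NaOAc in refluxing EtOH then closes ring C without selectivity, giving the racemic 6-geranylflavanone F2 together with the racemic 8-geranylflavanone F3. The isomer F3 is removed on silica gel. F2 is resolved by preparative HPLC on an amylose tris(3,5-dimethylphenylcarbamate) phase to give 9, and the unwanted antipode is re-racemised with NaOAc and recycled.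

**Step 3.**
- Possible failures:
  - The tetralithio species dissolves poorly.
  - The silyl group is lost or migrates to a ring A phenoxide.
  - Racemic ring closure occurs during the quench.
- Fallback (classical fully protected Claisen–Schmidt route), setting out from 3 and 4 and coming back at 9: 3 is converted with NaH/MOMCl in DMF into the tris-MOM ketone F4, and 4 with MOMCl/i-Pr2NEt in CH2Cl2 into the MOM-protected syringaldehyde F5. KOH in EtOH at 23 °C condenses these two to the tetra-MOM chalcone F6. HCl in MeOH at 23 °C removes all four acetals to give the free tetrahydroxychalcone F1, the same compound as in the fallback above. F1 is submitted to the cyclisation conditions of step 4 without the fluoride stage and gives 9 directly.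

**Step 1.**
- Possible failures:
  - O-alkylation competes with C-alkylation.
  - Double or geminal C-alkylation occurs.
  - The yield is therefore low.
- Fallback (reversed order of bond formation through directed ortho-metalation), setting out from 2 and coming back at 3: commercial phloroglucinol is protected (NaH, MOMCl, DMF) as 1,3,5-tris(methoxymethoxy)benzene F7. n-BuLi in THF at 0 °C lithiates between two acetal oxygens, and 2 alkylates the aryllithium to 2-geranyl-1,3,5-tris(methoxymethoxy)benzene F8. A second lithiation at a remaining position flanked by two OMOM groups, followed by N-methoxy-N-methylacetamide, gives the tris-MOM ketone F4. HCl in MeOH then releases 3.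

## Further compounds
F1 | step 4 | free tetrahydroxychalcone, (E)-3'-geranyl-2',4',6',4-tetrahydroxy-3,5-dimethoxychalcone | COc1cc(/C=C/C(=O)c2c(O)cc(O)c(C/C=C(\C)CCC=C(C)C)c2O)cc(OC)c1O
F2 | step 4 | racemic 6-geranylflavanone (racemate of 9) | COc1cc(C2CC(=O)c3c(cc(O)c(C/C=C(\C)CCC=C(C)C)c3O)O2)cc(OC)c1O
F3 | step 4 | racemic 8-geranylflavanone, 8-geranyl-5,7-dihydroxy-2-(4-hydroxy-3,5-dimethoxyphenyl)chroman-4-one | COc1cc(C2CC(=O)c3c(O)cc(O)c(C/C=C(\C)CCC=C(C)C)c3O2)cc(OC)c1O
F4 | step 3 | tris-MOM ketone, 3-geranyl-2,4,6-tris(methoxymethoxy)acetophenone | CC(=O)c1c(OCOC)cc(OCOC)c(C/C=C(\C)CCC=C(C)C)c1OCOC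
F5 | step 3 | MOM-protected syringaldehyde, 3,5-dimethoxy-4-(methoxymethoxy)benzaldehyde | COCOc1c(OC)cc(C=O)cc1OC
F6 | step 3 | tetra-MOM chalcone | COCOc1c(OC)cc(/C=C/C(=O)c2c(OCOC)cc(OCOC)c(C/C=C(\C)CCC=C(C)C)c2OCOC)cc1OC
F7 | step 1 | 1,3,5-tris(methoxymethoxy)benzene | COCOc1cc(OCOC)cc(OCOC)c1
F8 | step 1 | 2-geranyl-1,3,5-tris(methoxymethoxy)benzene | COCOc1cc(OCOC)c(C/C=C(\C)CCC=C(C)C)c(OCOC)c1
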